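Ring A of the chromene is cut at two neighbouring bonds: the C5–O bond of the free phenol and the bond from C6 to the inner carbonyl of the 1,2-diketone. A C5–C6 aryne, released by fluoride from a 6-trimethylsilyl-5-triflyloxy chromene that already carries the pyran ring, the C7 methoxy and the C8 prenyl group, inserts into the carboxyl C–O bond of a ketal-masked, MOM-protected 4-hydroxyphenylglyoxylic acid. One operation thus places oxygen on C5 and the acyl carbon on C6; the feature exploited is this ortho hydroxy-acyl pair on ring A with the C7 methoxy group flanking C6, which dictates the orientation. Acid then unmasks the diketone and the phenol.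

Key step: step 12

Assumption: the target is taken in the open 2-hydroxybenzil form drawn, which the C5–OH···O=C hydrogen bond should favour over the cyclic hemiketal tautomer.

Remark: with two free hydroxyls ortho to the formyl group the pyran ring could close on either oxygen, so the oxygen that becomes the C5 hydroxyl is kept as a silyl ether from step 2 to step 6. No structural error was found in the key-step precursors or product.

Step 1
Reactants: 1 2,6-dihydroxy-4-methoxybenzaldehyde; 2 allyl bromide
Product: 3 2-(allyloxy)-6-hydroxy-4-methoxybenzaldehyde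
Conditions: K2CO3 (1.1 equiv), 2 (1.05 equiv), acetone, 56 °C
Reagents that add atoms: none
Why: Williamson etherification of the symmetric bis-phenol should stop after one alkylation, because the remaining hydroxyl is held in a strong hydrogen bond to the aldehyde and is much less nucleophilic under carbonate conditions.

Step 2
Reactants: 3 2-(allyloxy)-6-hydroxy-4-methoxybenzaldehyde
Product: 4 2-(allyloxy)-6-[(tert-butyldimethylsilyl)oxy]-4-methoxybenzaldehyde
Conditions: TBSCl, imidazole, DMAP (cat.), DMF, rt
Reagents that add atoms: tert-butyldimethylsilyl chloride, CC(C)(C)[Si](C)(C)Cl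
Why: Standard silylation of a phenol caps the future C5 oxygen, so that only the oxygen regenerated by the Claisen step is free when the pyran ring closes; the silyl ether tolerates heat, metathesis and amine/boronic acid conditions and is later removed with fluoride, not acid.

Step 3
Reactants: 4 2-(allyloxy)-6-[(tert-butyldimethylsilyl)oxy]-4-methoxybenzaldehyde
Product: 5 3-allyl-6-[(tert-butyldimethylsilyl)oxy]-2-hydroxy-4-methoxybenzaldehyde
Conditions: PhNEt2, 190 °C
Reagents that add atoms: none
Why: The aromatic Claisen rearrangement ([3,3]-sigmatropic shift) should deliver the allyl group to the only unsubstituted ortho carbon, the one between the ether oxygen and the methoxy-bearing carbon, since the other ortho position carries the formyl group, and tautomerisation restores the phenol.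

Step 4
Reactants: 5 3-allyl-6-[(tert-butyldimethylsilyl)oxy]-2-hydroxy-4-methoxybenzaldehyde
Product: 6 6-[(tert-butyldimethylsilyl)oxy]-2-hydroxy-4-methoxy-3-(3-methylbut-2-enyl)benzaldehyde
Conditions: 2-methyl-2-butene (excess), second-generation Grubbs catalyst (H2IMes)(PCy3)Cl2Ru=CHPh (3 mol %), CH2Cl2, 40 °C
Reagents that add atoms: 2-methyl-2-butene, CC=C(C)C
Why: Olefin cross-metathesis of a terminal allyl arene with excess 2-methyl-2-butene is a dependable allyl-to-prenyl conversion, driven by loss of propene and tolerant of phenol, aldehyde and silyl ether, and the new alkene terminus bears two methyl groups, so no geometry has to be controlled.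

Step 5
Reactants: 6 6-[(tert-butyldimethylsilyl)oxy]-2-hydroxy-4-methoxy-3-(3-methylbut-2-enyl)benzaldehyde; 7 (2-methylprop-1-en-1-yl)boronic acid
Product: 10 tert-butyl{[7-methoxy-2,2-dimethyl-8-(3-methylbut-2-enyl)-2H-chromen-5-yl]oxy}dimethylsilane, via Petasis aminophenol 8 (not isolated), via ortho-quinone methide 9 (not isolated)
Conditions: 7 (1.5 equiv), Bn2NH (20 mol %), 1,4-dioxane, 90 °C
Reagents that add atoms: none
Why: In this amine-catalysed Petasis borono-Mannich chromene annulation the ortho phenol directs alkenyl transfer from boron to the iminium carbon to give racemic 8, which ejects dibenzylamine to form 9 and closes by oxa-6π electrocyclisation onto the only free phenolic oxygen, fixing O1 beside the prenylated C8.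

Step 6
Reactants: 10 tert-butyl{[7-methoxy-2,2-dimethyl-8-(3-methylbut-2-enyl)-2H-chromen-5-yl]oxy}dimethylsilane
Product: 11 7-methoxy-2,2-dimethyl-8-(3-methylbut-2-enyl)-2H-chromen-5-ol
Conditions: TBAF, AcOH, THF, 0 °C
Reagents that add atoms: none
Why: Fluoride-induced cleavage of the aryl silyl ether should free the C5 phenol under buffered, non-acidic conditions that leave the electron-rich, acid-sensitive chromene and the prenyl group untouched.

Step 7
Reactants: 11 7-methoxy-2,2-dimethyl-8-(3-methylbut-2-enyl)-2H-chromen-5-ol
Product: 12 6-bromo-7-methoxy-2,2-dimethyl-8-(3-methylbut-2-enyl)-2H-chromen-5-ol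
Conditions: NBS (1.0 equiv), i-Pr2NH (10 mol %), CH2Cl2, −78 °C
Reagents that add atoms: N-bromosuccinimide, O=C1CCC(=O)N1Br
Why: Electrophilic aromatic bromination of a phloroglucinol-type phenol is expected to be much faster at −78 °C than attack on either alkene, and C6, flanked by hydroxyl and methoxy and para to O1, is the only ring carbon that still bears hydrogen.

Step 8
Reactants: 12 6-bromo-7-methoxy-2,2-dimethyl-8-(3-methylbut-2-enyl)-2H-chromen-5-ol
Product: 15 7-methoxy-2,2-dimethyl-8-(3-methylbut-2-enyl)-6-(trimethylsilyl)-2H-chromen-5-yl trifluoromethanesulfonate, via trimethylsilyl ether 13 (not isolated), via lithium phenoxide 14 (not isolated)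
Conditions: HMDS, THF, 65 °C, then evaporation in the same flask; n-BuLi, THF, −100 → −78 °C; Tf2O, −100 → −78 °C
Reagents that add atoms: hexamethyldisilazane, C[Si](C)(C)N[Si](C)(C)C; trifluoromethanesulfonic anhydride, O=S(=O)(OS(=O)(=O)C(F)(F)F)C(F)(F)F
Why: This is the standard one-flask route to ortho-silylaryl triflates, in which O-silylation, bromine–lithium exchange at C6, anionic 1,3 O→C silyl shift (retro-Brook rearrangement) to phenoxide 14 and O-triflation follow one another, the exchange being far faster at low temperature than deprotonation at allylic or benzylic positions.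

Step 9
Reactants: 16 methyl 2-(4-hydroxyphenyl)-2-oxoacetate
Product: 17 methyl 2-(4-hydroxyphenyl)-2,2-dimethoxyacetate
Conditions: HC(OMe)3, MeOH, H2SO4 (cat.), 65 °C; then NaHCO3
Reagents that add atoms: trimethyl orthoformate, COC(OC)OC; methanol, CO
Why: Acid-catalysed ketalisation of the activated α-keto ester carbonyl, with the orthoformate consuming the water released, should mask the ketone as its dimethyl ketal while phenol and methyl ester stay unchanged.

Step 10
Reactants: 17 methyl 2-(4-hydroxyphenyl)-2,2-dimethoxyacetate
Product: 18 methyl 2,2-dimethoxy-2-[4-(methoxymethoxy)phenyl]acetate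
Conditions: MOMCl, i-Pr2NEt, CH2Cl2, 0 °C → rt
Reagents that add atoms: chloromethyl methyl ether, COCCl
Why: Base-mediated O-alkylation of the phenol proceeds under conditions that preserve the ketal, and the resulting acetal ether is inert to fluoride and carboxylate at high temperature yet leaves in the same acid treatment as the ketal.

Step 11
Reactants: 18 methyl 2,2-dimethoxy-2-[4-(methoxymethoxy)phenyl]acetate
Product: 19 2,2-dimethoxy-2-[4-(methoxymethoxy)phenyl]acetic acid
Conditions: LiOH·H2O, THF/MeOH/H2O, rt; then 1 M HCl to pH 4, 0 °C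
Reagents that add atoms: lithium hydroxide, [Li+].[OH-]
Why: Saponification of the methyl ester, activated by its two α-alkoxy groups, gives the carboxylate, and brief cold acidification to pH 4 should liberate the acid without touching the ketal or the MOM ether.

Step 12
Reactants: 15 7-methoxy-2,2-dimethyl-8-(3-methylbut-2-enyl)-6-(trimethylsilyl)-2H-chromen-5-yl trifluoromethanesulfonate; 19 2,2-dimethoxy-2-[4-(methoxymethoxy)phenyl]acetic acid
Product: 21 1-[5-hydroxy-7-methoxy-2,2-dimethyl-8-(3-methylbut-2-enyl)-2H-chromen-6-yl]-2,2-dimethoxy-2-[4-(methoxymethoxy)phenyl]ethanone, via C5–C6 aryne 20 (not isolated)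
Conditions: 19 (1.5 equiv), CsF (4 equiv), THF, 125 °C, sealed tube
Reagents that add atoms: none
Why: Fluoride attacks the C6 silicon and triflate departs from C5, giving aryne 20; the carboxylate of 19 bonds through oxygen to C5, and the C6 aryl anion so formed, held next to the new aryl ester, adds to its carbonyl through a four-membered transition state that opens to the C5 phenoxide and the C6 ketone. This is the known fluoride-induced insertion of arynes into the C–O bond of carboxylic acids that yields ortho-hydroxyaryl ketones, applied here to a hindered α,α-dialkoxy acid and a tetrasubstituted aryne. No ring is closed and no stereocenter is formed. The selectivity needed is the orientation of addition, and it is secured by the C7 methoxy group, whose inductive withdrawal stabilises negative charge on the adjacent C6 and so sends the nucleophile to the remote C5, as with other 3-alkoxyarynes. Chemoselectivity rests on the dimethyl ketal (no α-keto carbonyl within reach of the anion), on the MOM ether (no phenoxide to O-arylate) and on the prenyl group being two atoms away from the aryne, too far for an intramolecular ene reaction. The acyl shift is intramolecular, which lets it reach a carbon flanked by two oxygen-bearing carbons, and the high temperature should favour it over protonation of the aryl anion to the aryl ester.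

Step 13
Reactants: 21 1-[5-hydroxy-7-methoxy-2,2-dimethyl-8-(3-methylbut-2-enyl)-2H-chromen-6-yl]-2,2-dimethoxy-2-[4-(methoxymethoxy)phenyl]ethanone
Product: 22 1-[5-hydroxy-7-methoxy-2,2-dimethyl-8-(3-methylbut-2-enyl)-2H-chromen-6-yl]-2-(4-hydroxyphenyl)ethane-1,2-dione
Conditions: 3 M aq. HCl, THF, 45 °C
Reagents that add atoms: water, O
Why: Acid-catalysed acetal hydrolysis should remove the methoxymethyl ether and turn the dimethyl ketal into the ketone in one operation, the para-oxygenated aryl ring stabilising the oxocarbenium ion, while the C6-acylated chromene and the prenyl group, which has no free ortho hydroxyl to cyclise onto, tolerate dilute acid.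

Compound list
1 | 2,6-dihydroxy-4-methoxybenzaldehyde | COc1cc(O)c(C=O)c(O)c1 | starting material
2 | allyl bromide | C=CCBr | starting material
3 | 2-(allyloxy)-6-hydroxy-4-methoxybenzaldehyde | COc1cc(O)c(C=O)c(OCC=C)c1 | intermediate
4 | 2-(allyloxy)-6-[(tert-butyldimethylsilyl)oxy]-4-methoxybenzaldehyde | COc1cc(O[Si](C)(C)C(C)(C)C)c(C=O)c(OCC=C)c1 | intermediate
5 | 3-allyl-6-[(tert-butyldimethylsilyl)oxy]-2-hydroxy-4-methoxybenzaldehyde | COc1cc(O[Si](C)(C)C(C)(C)C)c(C=O)c(O)c1CC=C | intermediate
6 | 6-[(tert-butyldimethylsilyl)oxy]-2-hydroxy-4-methoxy-3-(3-methylbut-2-enyl)benzaldehyde | COc1cc(O[Si](C)(C)C(C)(C)C)c(C=O)c(O)c1CC=C(C)C | intermediate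
7 | (2-methylprop-1-en-1-yl)boronic acid | CC(C)=CB(O)O | starting material
8 | 3-[(tert-butyldimethylsilyl)oxy]-2-[1-(dibenzylamino)-3-methylbut-2-enyl]-5-methoxy-6-(3-methylbut-2-enyl)phenol, racemic | COc1cc(O[Si](C)(C)C(C)(C)C)c(C(C=C(C)C)N(Cc2ccccc2)Cc2ccccc2)c(O)c1CC=C(C)C | intermediate (not isolated)
9 | (6Z)-5-[(tert-butyldimethylsilyl)oxy]-3-methoxy-2-(3-methylbut-2-enyl)-6-(3-methylbut-2-enylidene)cyclohexa-2,4-dien-1-one | CC(C)=C/C=C1\C(=O)C(CC=C(C)C)=C(OC)C=C1O[Si](C)(C)C(C)(C)C | intermediate (not isolated)
10 | tert-butyl{[7-methoxy-2,2-dimethyl-8-(3-methylbut-2-enyl)-2H-chromen-5-yl]oxy}dimethylsilane | COc1cc(O[Si](C)(C)C(C)(C)C)c2C=CC(C)(C)Oc2c1CC=C(C)C | intermediate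
11 | 7-methoxy-2,2-dimethyl-8-(3-methylbut-2-enyl)-2H-chromen-5-ol | COc1cc(O)c2C=CC(C)(C)Oc2c1CC=C(C)C | intermediate
12 | 6-bromo-7-methoxy-2,2-dimethyl-8-(3-methylbut-2-enyl)-2H-chromen-5-ol | COc1c(Br)c(O)c2C=CC(C)(C)Oc2c1CC=C(C)C | intermediate
13 | {[6-bromo-7-methoxy-2,2-dimethyl-8-(3-methylbut-2-enyl)-2H-chromen-5-yl]oxy}trimethylsilane | COc1c(Br)c(O[Si](C)(C)C)c2C=CC(C)(C)Oc2c1CC=C(C)C | intermediate (not isolated)
14 | lithium 7-methoxy-2,2-dimethyl-8-(3-methylbut-2-enyl)-6-(trimethylsilyl)-2H-chromen-5-olate | COc1c([Si](C)(C)C)c([O-])c2C=CC(C)(C)Oc2c1CC=C(C)C.[Li+] | intermediate (not isolated)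
15 | 7-methoxy-2,2-dimethyl-8-(3-methylbut-2-enyl)-6-(trimethylsilyl)-2H-chromen-5-yl trifluoromethanesulfonate | COc1c(CC=C(C)C)c2OC(C)(C)C=Cc2c(OS(=O)(=O)C(F)(F)F)c1[Si](C)(C)C | intermediate
16 | methyl 2-(4-hydroxyphenyl)-2-oxoacetate | COC(=O)C(=O)c1ccc(O)cc1 | starting material
17 | methyl 2-(4-hydroxyphenyl)-2,2-dimethoxyacetate | COC(=O)C(OC)(OC)c1ccc(O)cc1 | intermediate
18 | methyl 2,2-dimethoxy-2-[4-(methoxymethoxy)phenyl]acetate | COCOc1ccc(cc1)C(OC)(OC)C(=O)OC | intermediate
19 | 2,2-dimethoxy-2-[4-(methoxymethoxy)phenyl]acetic acid | COCOc1ccc(cc1)C(OC)(OC)C(=O)O | intermediate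
20 | 7-methoxy-2,2-dimethyl-8-(3-methylbut-2-enyl)-5,6-didehydro-2H-chromene (C5–C6 aryne) | COC1=C(CC=C(C)C)C2=C(C=CC(C)(C)O2)C#C1 | intermediate (not isolated)
21 | 1-[5-hydroxy-7-methoxy-2,2-dimethyl-8-(3-methylbut-2-enyl)-2H-chromen-6-yl]-2,2-dimethoxy-2-[4-(methoxymethoxy)phenyl]ethanone | COc1c(CC=C(C)C)c2OC(C)(C)C=Cc2c(O)c1C(=O)C(OC)(OC)c1ccc(OCOC)cc1 | intermediate
22 | 1-[5-hydroxy-7-methoxy-2,2-dimethyl-8-(3-methylbut-2-enyl)-2H-chromen-6-yl]-2-(4-hydroxyphenyl)ethane-1,2-dione | COc1c(CC=C(C)C)c2c(c(O)c1C(=O)C(=O)c1ccc(O)cc1)C=CC(C)(C)O2 | target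

Total step count: 13. Longest linear sequence: 10 steps (steps 1 to 8, then 12 and 13); the acid branch (steps 9 to 11) joins at step 12.

Steps most likely to fail

Step 12. The C6 aryl anion may be protonated by bifluoride or free acid before the acyl group migrates, so that the reaction stops at the aryl ester. The 1,3-acyl shift onto the hindered carbonyl next to the quaternary ketal carbon may also be slow, or the orientation of addition may erode. The fallback forms the same C6–acyl bond by an anionic Fries-type shift instead of an aryne. It sets out from bromophenol 12 and acid 19. Esterification (EDC·HCl, DMAP, CH2Cl2) should give the aryl ester 6-bromo-7-methoxy-2,2-dimethyl-8-(3-methylbut-2-enyl)-2H-chromen-5-yl 2,2-dimethoxy-2-[4-(methoxymethoxy)phenyl]acetate F1. Treatment with n-BuLi in THF at −100 °C should then cause bromine–lithium exchange at C6 and intramolecular 1,3 O→C acyl migration. Protonation of the lithium phenoxide on work-up comes back to the route at 21.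

Step 5. Iminium formation at the doubly ortho-substituted, electron-rich aldehyde may be slow, so that protodeboronation of 7 outruns alkenyl transfer. The fallback sets out from 6. Addition of Me2C=CHMgBr (2.5 equiv, THF, −78 → 0 °C, kept cold to prevent silyl migration) should give the racemic benzylic allylic alcohol 3-[(tert-butyldimethylsilyl)oxy]-2-(1-hydroxy-3-methylbut-2-enyl)-5-methoxy-6-(3-methylbut-2-enyl)phenol F2. Warming in toluene at 80 °C should dehydrate it to the same quinone methide 9, whose electrocyclisation comes back to the route at 10.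

Step 7. Electrophilic bromine may attack the prenyl or the chromene double bond, or oxidise the very electron-rich phenol, in competition with ring substitution. The fallback avoids halogenation altogether and sets out from 11. Carbamoylation (i-PrNCO, Et3N, CH2Cl2) should give 7-methoxy-2,2-dimethyl-8-(3-methylbut-2-enyl)-2H-chromen-5-yl N-isopropylcarbamate F3. Directed ortho-metalation at the carbon between the carbamate and the methoxy group (TMSOTf, TMEDA; then n-BuLi, Et2O, −78 °C; TMSCl; mild acidic work-up) should give 7-methoxy-2,2-dimethyl-8-(3-methylbut-2-enyl)-6-(trimethylsilyl)-2H-chromen-5-yl N-isopropylcarbamate F4. One-pot carbamate cleavage and triflation (Et2NH, DBU, MeCN, 40 °C; then PhNTf2) comes back to the route at 15, bypassing 12 to 14.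

Further compounds
F1 | step 12 | 6-bromo-7-methoxy-2,2-dimethyl-8-(3-methylbut-2-enyl)-2H-chromen-5-yl 2,2-dimethoxy-2-[4-(methoxymethoxy)phenyl]acetate | COc1c(Br)c(OC(=O)C(OC)(OC)c3ccc(OCOC)cc3)c2C=CC(C)(C)Oc2c1CC=C(C)C
F2 | step 5 | 3-[(tert-butyldimethylsilyl)oxy]-2-(1-hydroxy-3-methylbut-2-enyl)-5-methoxy-6-(3-methylbut-2-enyl)phenol, racemic | COc1cc(O[Si](C)(C)C(C)(C)C)c(C(O)C=C(C)C)c(O)c1CC=C(C)C
F3 | step 7 | 7-methoxy-2,2-dimethyl-8-(3-methylbut-2-enyl)-2H-chromen-5-yl N-isopropylcarbamate | COc1cc(OC(=O)NC(C)C)c2C=CC(C)(C)Oc2c1CC=C(C)C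
F4 | step 7 | 7-methoxy-2,2-dimethyl-8-(3-methylbut-2-enyl)-6-(trimethylsilyl)-2H-chromen-5-yl N-isopropylcarbamate | COc1c([Si](C)(C)C)c(OC(=O)NC(C)C)c2C=CC(C)(C)Oc2c1CC=C(C)C
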